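**Retrosynthetic overview**
1. Endgame on ring B: acid 31 comes from its 2-(trimethylsilyl)ethyl ester 30. C8=CH2/C7H2 comes from formate hydrogenolysis of a C7 allylic carbonate, C17 from a Mannich methylenation, the C9 side chain from a copper-catalysed 1,4-addition to the C8=C9–C7=O enone, and the 3α-OAc from a C3 ketone.
2. Key disconnection C4–C5: ring A is closed by a catalytic enantioselective, desymmetrising intramolecular Michael addition. The donor is an α-methyl-β-keto ester (C3, C4, C18, C19) and the acceptor an achiral 4,4-disubstituted cyclohexa-2,5-dienone (ring B with a temporary C7 ketone); C4, C5 and C10 are set at once.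
3. Enabling feature: C4 of ring A carries CH3 and CO2H next to oxygenated C3 (a latent stabilised C4 carbanion). H-5 is cis to the C10 methyl, so C4 and C1 lie on the same face of ring B, which is the only outcome a tether anchored on C10 can give. With C7 as a ketone, ring B gains a mirror plane through C7 and C10.
4. Precursor 16 comes from dienone acid 10 and methylmalonic half ester 13; acid 10 comes from propanal, methyl acrylate and methyl vinyl ketone.
5. Ring order: ring B first (Robinson annulation, step 2), ring A second and last (step 7).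

Key step: step 7

Remark: labdane numbering is used (ring A = C1–C5, C10; ring B = C5–C10), and β is the face of the C10 methyl. The SMILES is read as 3R,4R,5S,9S,10R. This means H-5 is cis to the C10 methyl (cis-fused decalin, 5β-H), with 3α-OAc, 4β-CO2H (C19) and a 9β side chain.

**Step 1**
Reactants: 1 propanal; 2 methyl acrylate
Product: 5 methyl 4-methyl-5-oxopentanoate (racemic), via enamine 3 (not isolated), via adduct enamine 4 (not isolated)
Conditions: pyrrolidine, K2CO3, 0 °C; 2, MeCN, reflux; AcOH, H2O, reflux
Reagents that add atoms: water, O; pyrrolidine, C1CCNC1 (stays only in 3 and 4)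
Why: Stork enamine Michael addition, in which the β-carbon of the propanal enamine adds to the acrylate and hydrolysis returns the aldehyde; the new centre is racemic and its chirality is erased in step 3.

**Step 2**
Reactants: 5 methyl 4-methyl-5-oxopentanoate; 6 methyl vinyl ketone
Product: 8 methyl 3-(1-methyl-4-oxocyclohex-2-en-1-yl)propanoate (racemic), via keto aldehyde 7 (not isolated)
Conditions: H2SO4 (cat.), toluene, 45 °C, then reflux, Dean–Stark
Reagents that add atoms: none
Why: Acid-catalysed Robinson annulation (Michael addition of the aldehyde enol, then aldol condensation) closes ring B and builds quaternary C10, racemic at this stage and without consequence.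

**Step 3**
Reactants: 8 methyl 3-(1-methyl-4-oxocyclohex-2-en-1-yl)propanoate
Product: 9 methyl 3-(1-methyl-4-oxocyclohexa-2,5-dien-1-yl)propanoate
Conditions: DDQ, 1,4-dioxane, reflux
Reagents that add atoms: none
Why: DDQ dehydrogenation of a 4,4-disubstituted cyclohexenone through its dienol gives the cross-conjugated dienone, whose mirror plane through C7 and C10 removes the racemic stereocentre.

**Step 4**
Reactants: 9 methyl 3-(1-methyl-4-oxocyclohexa-2,5-dien-1-yl)propanoate
Product: 10 3-(1-methyl-4-oxocyclohexa-2,5-dien-1-yl)propanoic acid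
Conditions: LiOH, THF/H2O, 0 °C; 1 M HCl
Reagents that add atoms: lithium hydroxide, [Li+].[OH-]
Why: Saponification of an unhindered primary-chain methyl ester, in which any hydroxide addition to the dienone is reversible and acid-induced dienone–phenol rearrangement is avoided.

**Step 5**
Reactants: 11 2,2,5-trimethyl-1,3-dioxane-4,6-dione (methyl Meldrum's acid); 12 2-(trimethylsilyl)ethanol
Product: 13 2-methyl-3-oxo-3-[2-(trimethylsilyl)ethoxy]propanoic acid (racemic)
Conditions: toluene, 105 °C
Reagents that add atoms: none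
Why: Alcoholysis of a Meldrum's acid derivative opens the ring with loss of acetone and gives the malonic half ester below its decarboxylation temperature.

**Step 6**
Reactants: 10 3-(1-methyl-4-oxocyclohexa-2,5-dien-1-yl)propanoic acid; 13 2-methyl-3-oxo-3-[2-(trimethylsilyl)ethoxy]propanoic acid
Product: 16 2-(trimethylsilyl)ethyl 2-methyl-5-(1-methyl-4-oxocyclohexa-2,5-dien-1-yl)-3-oxopentanoate, via acyl imidazole 14 (not isolated), via acylated half ester 15 (not isolated)
Conditions: CDI, THF, rt; then 13, MgCl2, Et3N, MeCN, 0 °C to rt; cold 1 M HCl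
Reagents that add atoms: 1,1'-carbonyldiimidazole, O=C(n1ccnc1)n1ccnc1 (its imidazolyl group stays only in 14)
Why: Masamune–Brooks β-keto ester synthesis (C-acylation of the magnesium malonate half ester, then decarboxylation); the magnesium chelate of the product is a poor donor toward the hindered dienone and is released by a cold acidic quench, so uncatalysed ring closure should not intervene, and C4 is a labile racemic centre.

**Step 7**
Reactants: 16 2-(trimethylsilyl)ethyl 2-methyl-5-(1-methyl-4-oxocyclohexa-2,5-dien-1-yl)-3-oxopentanoate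
Product: 17 2-(trimethylsilyl)ethyl (1R,4aR,8aS)-1,4a-dimethyl-2,7-dioxo-1,2,3,4,4a,7,8,8a-octahydronaphthalene-1-carboxylate (cis-fused)
Conditions: N-[3,5-bis(trifluoromethyl)phenyl]thiourea of 9-amino-9-deoxy-epi-quinidine or 9-amino-9-deoxy-epi-quinine (10 mol %, using the pseudoenantiomer that gives 17), toluene, 0 °C
Reagents that add atoms: none
Why: The quinuclidine nitrogen of the bifunctional catalyst deprotonates the β-keto ester, the thiourea binds the dienone carbonyl, C4 adds to C5 and the C6 enolate is protonated; the closest known reaction type is the cinchona (thio)urea-catalysed desymmetrising intramolecular Michael addition of stabilised carbon nucleophiles to 4,4-disubstituted cyclohexa-2,5-dienones. Ring A closes in the 6-(enolendo)-exo-trig mode through a chair-like transition state in which C3 is anti to C6. C5 is controlled by the tether: the C1–C2–C3 chain anchored on C10 can bring C4 only to the face of ring B on which C1 stands, so H-5 ends cis to the C10 methyl. C10 becomes stereogenic through the choice between the two enantiotopic β-carbons of the dienone, and this choice, hence the absolute configuration, is made by the chiral catalyst. C4 is controlled by enolate geometry: in the hydrogen-bonded U-shaped (Z) enolate the ester is cis to O-3 and points away from ring B (equatorial) while the smaller methyl lies under ring B (axial), which places the ester on the face of H-5 and the C10 methyl. The step needs C4 rather than C2 or O-3 as nucleophile and a single addition, which the substrate secures because C2 could only form a four-membered ring, O-addition is reversible, and the quaternary C4 of the product cannot attack the remaining C8=C9 enone.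

**Step 8**
Reactants: 17 bicyclic enedione ester
Product: 18 2-(trimethylsilyl)ethyl (1R,2R,4aR,8aS)-2-hydroxy-1,4a-dimethyl-7-oxo-1,2,3,4,4a,7,8,8a-octahydronaphthalene-1-carboxylate (3α-alcohol)
Conditions: NaBH4, MeOH/CH2Cl2 (1:1), −78 °C
Reagents that add atoms: none
Why: Chemoselective borohydride reduction, in which the saturated, ester-activated C3 ketone should react faster than the conjugated C7 ketone; hydride should come axially from the convex β face (the α face is covered by the C18 methyl and ring B) to give the equatorial 3α-alcohol, which also ends the risk of retro-Michael cleavage.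

**Step 9**
Reactants: 18 3α-hydroxy enone
Product: 19 2-(trimethylsilyl)ethyl (1R,2R,4aR,8aS)-2-acetoxy-1,4a-dimethyl-7-oxo-1,2,3,4,4a,7,8,8a-octahydronaphthalene-1-carboxylate
Conditions: Ac2O, pyridine, DMAP (cat.), CH2Cl2, rt
Reagents that add atoms: acetic anhydride, CC(=O)OC(C)=O
Why: DMAP-catalysed acetylation of the equatorial secondary alcohol installs the acetate of the target with retention at C3.

**Step 10**
Reactants: 20 4-bromobut-1-yne; 21 ethylene
Product: 22 5-bromo-3-methylidenepent-1-ene
Conditions: second-generation Grubbs catalyst RuCl2(=CHPh)(PCy3)(H2IMes) (cat.), ethylene atmosphere, CH2Cl2, rt to 40 °C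
Reagents that add atoms: none
Why: Cross enyne metathesis of a terminal alkyne with ethylene converts C≡CH into the 2-substituted buta-1,3-diene of the side chain (C11–C16); no stereocentre is formed.

**Step 11**
Reactants: 19 3α-acetoxy enone; 22 5-bromo-3-methylidenepent-1-ene
Product: 24 2-(trimethylsilyl)ethyl 3α-acetoxy-7-(trimethylsilyloxy)-17-nor-5β-labda-7,13(16),14-trien-19-oate, via Grignard reagent 23 (not isolated)
Conditions: 22, Mg, THF, rt; then CuBr·SMe2 (cat.), HMPA, TMSCl, 19, THF, −78 °C; Et3N, cold aq NaHCO3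
Reagents that add atoms: chlorotrimethylsilane, C[Si](C)(C)Cl; magnesium, [Mg] (stays only in 23)
Why: Copper-catalysed, TMSCl-accelerated conjugate addition of a Grignard reagent to a 4,4-disubstituted cyclohexenone; C9 should be attacked from the convex β face, anti to the C10–C1 bond, because the α face is covered by ring A and the C18 methyl, so the chain ends cis to the C10 methyl, and the enolate is trapped regiospecifically at C7/C8.

**Step 12**
Reactants: 24 silyl enol ether
Product: 27 2-(trimethylsilyl)ethyl 3α-acetoxy-7-oxo-5β-labda-8(17),13(16),14-trien-19-oate, via Mannich base 25 (not isolated), via ammonium iodide 26 (not isolated)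
Conditions: CH2=NMe2+ I− (Eschenmoser's salt), CH2Cl2, rt; MeI, Et2O, rt; sat. aq NaHCO3, CH2Cl2, rt
Reagents that add atoms: N,N-dimethylmethyleneiminium iodide, C=[N+](C)C.[I-]; iodomethane, CI (stays only in 26)
Why: Mannich reaction of the regiodefined silyl enol ether at C8, N-methylation and mild E1cB elimination introduce C17 as an α-methylene ketone; the weak base is chosen so that the double bond does not move into the ring and C9 is not touched.

**Step 13**
Reactants: 27 α-methylene ketone
Product: 28 2-(trimethylsilyl)ethyl 3α-acetoxy-7ξ-hydroxy-5β-labda-8(17),13(16),14-trien-19-oate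
Conditions: NaBH4, CeCl3·7H2O, MeOH, −78 °C
Reagents that add atoms: none
Why: Luche reduction gives clean 1,2-reduction of the enone; the configuration at C7 is of no consequence because C7 becomes CH2 in step 15.

**Step 14**
Reactants: 28 allylic alcohol
Product: 29 2-(trimethylsilyl)ethyl 3α-acetoxy-7ξ-(methoxycarbonyloxy)-5β-labda-8(17),13(16),14-trien-19-oate
Conditions: ClCO2Me, pyridine, DMAP (cat.), CH2Cl2, 0 °C
Reagents that add atoms: methyl chloroformate, COC(=O)Cl
Why: Carbonate formation turns the allylic alcohol into a leaving group that zerovalent palladium ionises at room temperature.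

**Step 15**
Reactants: 29 allylic methyl carbonate
Product: 30 2-(trimethylsilyl)ethyl 3α-acetoxy-5β-labda-8(17),13(16),14-trien-19-oate
Conditions: Pd(OAc)2 (cat.), PBu3, HCO2H, Et3N, THF, rt to 40 °C
Reagents that add atoms: none
Why: Tsuji–Trost ionisation followed by formate hydrogenolysis; the allylpalladium formate binds at the less hindered C17 terminus, loses CO2 and delivers hydride to the more substituted C7, which removes the temporary oxygen and leaves the exocyclic C8=C17 alkene, while the non-allylic C3 acetate is inert.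

**Step 16**
Reactants: 30 2-(trimethylsilyl)ethyl ester
Product: 31 3α-acetoxy-5β-labda-8(17),13(16),14-trien-19-oic acid (3R,4R,5S,9S,10R), the target
Conditions: TBAF, THF, 0 °C to rt; aq NH4Cl, dilute HCl to pH 4
Reagents that add atoms: none
Why: Fluoride attacks silicon and the β-silylethyl ester fragments to carboxylate, ethylene and Me3SiF, which frees the hindered C19 acid remote from its steric shielding and should leave the acetate, the diene, the exocyclic alkene and all stereocentres untouched.

**Compound list**
1 | propanal | CCC=O | starting material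
2 | methyl acrylate | C=CC(=O)OC | starting material
3 | (E)-1-(prop-1-en-1-yl)pyrrolidine | C/C=C/N1CCCC1 | intermediate
4 | methyl 4-methyl-5-(pyrrolidin-1-yl)pent-4-enoate | COC(=O)CCC(C)=CN1CCCC1 | intermediate
5 | methyl 4-methyl-5-oxopentanoate (racemic) | COC(=O)CCC(C)C=O | intermediate
6 | methyl vinyl ketone | CC(=O)C=C | starting material
7 | methyl 4-formyl-4-methyl-7-oxooctanoate (racemic) | COC(=O)CCC(C)(C=O)CCC(C)=O | intermediate
8 | methyl 3-(1-methyl-4-oxocyclohex-2-en-1-yl)propanoate (racemic) | COC(=O)CCC1(C)CCC(=O)C=C1 | intermediate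
9 | methyl 3-(1-methyl-4-oxocyclohexa-2,5-dien-1-yl)propanoate | COC(=O)CCC1(C)C=CC(=O)C=C1 | intermediate
10 | 3-(1-methyl-4-oxocyclohexa-2,5-dien-1-yl)propanoic acid | OC(=O)CCC1(C)C=CC(=O)C=C1 | intermediate
11 | 2,2,5-trimethyl-1,3-dioxane-4,6-dione | CC1C(=O)OC(C)(C)OC1=O | starting material
12 | 2-(trimethylsilyl)ethanol | C[Si](C)(C)CCO | starting material
13 | 2-methyl-3-oxo-3-[2-(trimethylsilyl)ethoxy]propanoic acid (racemic) | C[Si](C)(C)CCOC(=O)C(C)C(=O)O | intermediate
14 | 1-[3-(1-methyl-4-oxocyclohexa-2,5-dien-1-yl)propanoyl]imidazole | O=C(CCC1(C)C=CC(=O)C=C1)n1ccnc1 | intermediate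
15 | 2-methyl-2-{[2-(trimethylsilyl)ethoxy]carbonyl}-5-(1-methyl-4-oxocyclohexa-2,5-dien-1-yl)-3-oxopentanoic acid | C[Si](C)(C)CCOC(=O)C(C)(C(=O)O)C(=O)CCC1(C)C=CC(=O)C=C1 | intermediate
16 | 2-(trimethylsilyl)ethyl 2-methyl-5-(1-methyl-4-oxocyclohexa-2,5-dien-1-yl)-3-oxopentanoate (C4 labile) | C[Si](C)(C)CCOC(=O)C(C)C(=O)CCC1(C)C=CC(=O)C=C1 | intermediate
17 | 2-(trimethylsilyl)ethyl (1R,4aR,8aS)-1,4a-dimethyl-2,7-dioxo-1,2,3,4,4a,7,8,8a-octahydronaphthalene-1-carboxylate | C1=CC(=O)C[C@H]2[C@]1(C)CCC(=O)[C@]2(C)C(=O)OCC[Si](C)(C)C | intermediate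
18 | 2-(trimethylsilyl)ethyl (1R,2R,4aR,8aS)-2-hydroxy-1,4a-dimethyl-7-oxo-1,2,3,4,4a,7,8,8a-octahydronaphthalene-1-carboxylate | C1=CC(=O)C[C@H]2[C@]1(C)CC[C@@H](O)[C@]2(C)C(=O)OCC[Si](C)(C)C | intermediate
19 | 2-(trimethylsilyl)ethyl (1R,2R,4aR,8aS)-2-acetoxy-1,4a-dimethyl-7-oxo-1,2,3,4,4a,7,8,8a-octahydronaphthalene-1-carboxylate | C1=CC(=O)C[C@H]2[C@]1(C)CC[C@@H](OC(C)=O)[C@]2(C)C(=O)OCC[Si](C)(C)C | intermediate
20 | 4-bromobut-1-yne | C#CCCBr | starting material
21 | ethylene | C=C | starting material
22 | 5-bromo-3-methylidenepent-1-ene | C=CC(=C)CCBr | intermediate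
23 | (3-methylidenepent-4-en-1-yl)magnesium bromide | C=CC(=C)CC[Mg]Br | intermediate
24 | 2-(trimethylsilyl)ethyl 3α-acetoxy-7-(trimethylsilyloxy)-17-nor-5β-labda-7,13(16),14-trien-19-oate | C=CC(=C)CC[C@H]1C=C(O[Si](C)(C)C)C[C@H]2[C@]1(C)CC[C@@H](OC(C)=O)[C@]2(C)C(=O)OCC[Si](C)(C)C | intermediate
25 | 2-(trimethylsilyl)ethyl 3α-acetoxy-17-(dimethylamino)-7-oxo-5β,8ξ-labda-13(16),14-dien-19-oate | C=CC(=C)CC[C@H]1C(CN(C)C)C(=O)C[C@H]2[C@]1(C)CC[C@@H](OC(C)=O)[C@]2(C)C(=O)OCC[Si](C)(C)C | intermediate
26 | N-methyl (trimethylammonium) iodide of 25 | C=CC(=C)CC[C@H]1C(C[N+](C)(C)C)C(=O)C[C@H]2[C@]1(C)CC[C@@H](OC(C)=O)[C@]2(C)C(=O)OCC[Si](C)(C)C.[I-] | intermediate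
27 | 2-(trimethylsilyl)ethyl 3α-acetoxy-7-oxo-5β-labda-8(17),13(16),14-trien-19-oate | C=CC(=C)CC[C@H]1C(=C)C(=O)C[C@H]2[C@]1(C)CC[C@@H](OC(C)=O)[C@]2(C)C(=O)OCC[Si](C)(C)C | intermediate
28 | 2-(trimethylsilyl)ethyl 3α-acetoxy-7ξ-hydroxy-5β-labda-8(17),13(16),14-trien-19-oate | C=CC(=C)CC[C@H]1C(=C)C(O)C[C@H]2[C@]1(C)CC[C@@H](OC(C)=O)[C@]2(C)C(=O)OCC[Si](C)(C)C | intermediate
29 | 2-(trimethylsilyl)ethyl 3α-acetoxy-7ξ-(methoxycarbonyloxy)-5β-labda-8(17),13(16),14-trien-19-oate | C=CC(=C)CC[C@H]1C(=C)C(OC(=O)OC)C[C@H]2[C@]1(C)CC[C@@H](OC(C)=O)[C@]2(C)C(=O)OCC[Si](C)(C)C | intermediate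
30 | 2-(trimethylsilyl)ethyl 3α-acetoxy-5β-labda-8(17),13(16),14-trien-19-oate | C=CC(=C)CC[C@H]1C(=C)CC[C@H]2[C@]1(C)CC[C@@H](OC(C)=O)[C@]2(C)C(=O)OCC[Si](C)(C)C | intermediate
31 | 3α-acetoxy-5β-labda-8(17),13(16),14-trien-19-oic acid (3R,4R,5S,9S,10R) | C=CC(=C)CC[C@H]1C(=C)CC[C@H]2[C@]1(C)CC[C@@H](OC(C)=O)[C@]2(C)C(=O)O | target

**Step count**
Total steps: 16. Longest linear sequence: 14 steps (1–4, 6–9, 11–16).

**Steps most likely to fail**

1. **Step 7.**
   - What may go wrong: bond formation between the fully substituted C4 and the neopentyl C5 may be slow. Discrimination between the two enantiotopic enone carbons may be weak. Retro-Michael equilibration may erode the configuration at C4.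
   - Fallback: a covalent auxiliary in place of a hydrogen-bonding catalyst, from 16 back to 17. Condensation of 16 with (R)-1-phenylethylamine (p-TsOH cat., toluene, molecular sieves) should give the internally hydrogen-bonded Z-enamino ester F1, whose geometry fixes the ester cis to nitrogen.
   - Warming F1 with MgBr2·OEt2 in THF should trigger the auxiliary-controlled aza-ene-type Michael addition, with attack anti to the phenyl group, to give the bicyclic imine F2. Hydrolysis with aqueous AcOH returns 17.

2. **Step 15.**
   - What may go wrong: hydride may be delivered to the wrong allyl terminus, β-hydride elimination may give a ring diene, or the allylpalladium or palladium hydride species may engage the side-chain diene.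
   - Fallback: a metal-hydride-free reductive allylic transposition, from 28 back to 30. A 1,3-transposition of 28 catalysed by Ph3SiOReO3 (Et2O, 0 °C) should give the more stable primary allylic alcohol F3 (C7=C8, C17–OH).
   - Mitsunobu displacement of F3 with 2-nitrobenzenesulfonylhydrazide (PPh3, DEAD, THF, −30 °C) gives the sulfonylhydrazine F4. On warming, F4 loses the sulfinic acid to give the allylic diazene F5.
   - The retro-ene loss of nitrogen from F5 places hydrogen on C7 and the double bond at C8=C17, which is 30.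

3. **Step 8.**
   - What may go wrong: competing 1,2- or 1,4-reduction of the C7 enone beside the hindered C3 ketone.
   - Fallback: reduce everything and re-oxidise selectively, from 17 back to 18. Luche reduction of both carbonyl groups of 17 gives the 3α,7ξ-diol F6. MnO2 in CH2Cl2 oxidises only the allylic C7 alcohol and returns 18.

**Further compounds**
F1 | step 7 | 2-(trimethylsilyl)ethyl (Z)-2-methyl-5-(1-methyl-4-oxocyclohexa-2,5-dien-1-yl)-3-{[(1R)-1-phenylethyl]amino}pent-2-enoate (Z-enamino ester) | C[Si](C)(C)CCOC(=O)/C(C)=C(\N[C@H](C)c1ccccc1)CCC1(C)C=CC(=O)C=C1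
F2 | step 7 | C3 N-[(1R)-1-phenylethyl]imine of 17 (bicyclic imine) | C1=CC(=O)C[C@H]2[C@]1(C)CCC(=N[C@H](C)c3ccccc3)[C@]2(C)C(=O)OCC[Si](C)(C)C
F3 | step 15 | 2-(trimethylsilyl)ethyl 3α-acetoxy-17-hydroxy-5β-labda-7,13(16),14-trien-19-oate (primary allylic alcohol) | C=CC(=C)CC[C@H]1C(CO)=CC[C@H]2[C@]1(C)CC[C@@H](OC(C)=O)[C@]2(C)C(=O)OCC[Si](C)(C)C
F4 | step 15 | C17 N-amino-N-(2-nitrobenzenesulfonyl)amine derived from F3 (sulfonylhydrazine) | C=CC(=C)CC[C@H]1C(CN(N)S(=O)(=O)c3ccccc3[N+](=O)[O-])=CC[C@H]2[C@]1(C)CC[C@@H](OC(C)=O)[C@]2(C)C(=O)OCC[Si](C)(C)C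
F5 | step 15 | C17 monoalkyl diazene derived from F4 (allylic diazene) | C=CC(=C)CC[C@H]1C(CN=N)=CC[C@H]2[C@]1(C)CC[C@@H](OC(C)=O)[C@]2(C)C(=O)OCC[Si](C)(C)C
F6 | step 8 | 2-(trimethylsilyl)ethyl (1R,2R,4aR,8aS)-2,7ξ-dihydroxy-1,4a-dimethyl-1,2,3,4,4a,7,8,8a-octahydronaphthalene-1-carboxylate (3α,7ξ-diol) | C1=CC(O)C[C@H]2[C@]1(C)CC[C@@H](O)[C@]2(C)C(=O)OCC[Si](C)(C)C
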